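**Strategy.** The target is cut at the CH2–CH2 single bond between the trisubstituted side-chain alkene and the cyclohexenone. Its ring-side carbon, the CH2 on C1 of the 2,6,6-trimethyl-3-oxocyclohex-1-ene ring, is the γ-carbon of the enone. A throw-away allyl carboxylate on it makes it by far the most acidic site of the C10 ring fragment. The sodium dienolate is alkylated by the primary (E)-allylic bromide of the complete 1,2-dioxane propanoate (C16), and Pd(0) then removes allyl and CO2 in the same flask. The dioxane is built beforehand by a syn-aldol, oxetane opening by a hydroperoxide with inversion at C3, and axial C-methylation at C6.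

Key step: step 16

Remark: CIP analysis of the target gives the (2S,3S,6R,E) isomer; in the text C3 and C6 are the dioxane carbons and the "exocyclic CH2" is the CH2 on C1 of the cyclohexenone.

**Step 1**
Reactants: 1 5-bromo-2-methylpent-2-ene; 2 methyl 4-chloro-4-oxobutanoate
Product: 4 methyl 8-methyl-4-oxonon-7-enoate, via Grignard reagent 3 (not isolated)
Conditions: Mg, THF, rt; then 2, Fe(acac)3 (3 mol %), THF, −78 °C
Reagents that add atoms: none
Why: Iron-catalysed acylation of the homoprenyl Grignard reagent (Grignard cross-coupling) is much faster at the acid chloride than at the methyl ester or the product ketone, so the γ-keto ester should form without over-addition.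

**Step 2**
Reactants: 4 methyl 8-methyl-4-oxonon-7-enoate
Product: 5 methyl 4,4-dimethoxy-8-methylnon-7-enoate
Conditions: HC(OMe)3, MeOH, p-TsOH (cat.), rt
Reagents that add atoms: trimethyl orthoformate, COC(OC)OC; methanol, CO
Why: Acid-catalysed ketalisation with the orthoformate as water scavenger masks the ketone as a dimethyl ketal that survives the hydride and organolithium steps and is later the direct source of the hydroperoxy ketal.

**Step 3**
Reactants: 5 methyl 4,4-dimethoxy-8-methylnon-7-enoate
Product: 6 4,4-dimethoxy-8-methylnon-7-enal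
Conditions: DIBAL-H, CH2Cl2, −78 °C; Rochelle salt
Reagents that add atoms: none
Why: Partial ester reduction with DIBAL-H stops at the aldehyde because the tetrahedral aluminium hemiacetal is stable at −78 °C.

**Step 4**
Reactants: 6 4,4-dimethoxy-8-methylnon-7-enal; 7 (4S)-4-benzyl-3-propanoyl-1,3-oxazolidin-2-one
Product: 9 (4S)-4-benzyl-3-[(2S,3R)-3-hydroxy-6,6-dimethoxy-2,10-dimethylundec-9-enoyl]-1,3-oxazolidin-2-one, via boron enolate 8 (not isolated)
Conditions: 7, Bu2BOTf, i-Pr2NEt, CH2Cl2, 0 → −78 °C; 6, −78 → 0 °C; H2O2, MeOH, pH 7 buffer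
Reagents that add atoms: none
Why: Evans syn-aldol reaction: the (Z)-boron enolate reacts through a chair Zimmerman–Traxler transition state on the face away from the benzyl group, which sets C2 as (S) and the C3 carbinol as (R); ketal and alkene are inert.

**Step 5**
Reactants: 9 the aldol adduct
Product: 10 (2R,3R)-6,6-dimethoxy-2,10-dimethylundec-9-ene-1,3-diol
Conditions: LiBH4, MeOH (1 equiv), THF, 0 °C
Reagents that add atoms: none
Why: Reductive cleavage of the imide by LiBH4 releases the primary alcohol and the auxiliary without touching either stereocentre (the C2 descriptor changes from S to R only through the CIP priorities).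

**Step 6**
Reactants: 10 (2R,3R)-6,6-dimethoxy-2,10-dimethylundec-9-ene-1,3-diol
Product: 12 (2R,3R)-2-(3,3-dimethoxy-7-methyloct-6-en-1-yl)-3-methyloxetane, via primary tosylate 11 (not isolated)
Conditions: n-BuLi (1 equiv), THF, 0 °C; TsCl (1 equiv); n-BuLi (1 equiv), 0 → 60 °C
Reagents that add atoms: none
Why: One-pot oxetane synthesis: the primary lithium alkoxide is sulfonylated selectively and the secondary alkoxide closes the ring by intramolecular Williamson substitution (4-exo-tet) at the primary carbon, so both stereocentres are retained.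

**Step 7**
Reactants: 12 (2R,3R)-2-(3,3-dimethoxy-7-methyloct-6-en-1-yl)-3-methyloxetane
Product: 14 (2R)-2-[(3S)-6-methoxy-6-(4-methylpent-3-en-1-yl)-1,2-dioxan-3-yl]propan-1-ol (both C6 epimers), via hydroperoxy ketal 13 (not isolated)
Conditions: H2O2·urea, PPTS (cat.), MeOH, 0 °C; work-up; Yb(OTf)3 (cat.), CH2Cl2, 0 °C → rt
Reagents that add atoms: hydrogen peroxide (as urea adduct), OO
Why: Acid-catalysed exchange of one methoxy group for OOH gives the α-methoxy hydroperoxide, whose OOH group opens the Lewis-acid-activated oxetane at its secondary carbon in the only feasible 6-exo mode (intramolecular hydroperoxide–oxetane opening) with inversion, which sets dioxane C3 as (S) and frees the CH2OH arm; the ketal carbon C6 is settled in step 8.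

**Step 8**
Reactants: 14 the 6-methoxy-1,2-dioxane alcohol
Product: 15 (2R)-2-[(3S,6R)-6-methyl-6-(4-methylpent-3-en-1-yl)-1,2-dioxan-3-yl]propan-1-ol
Conditions: AlMe3 (4 equiv), CH2Cl2, −78 → 0 °C; Rochelle salt
Reagents that add atoms: trimethylaluminium, C[Al](C)C
Why: Proposed new method: AlMe3 first turns the primary OH into an aluminium alkoxide and then ionises the C6–OMe bond to the cyclic peroxycarbenium ion (half-chair, C3 side chain pseudo-equatorial); methyl is transferred from aluminium along the axial trajectory on the face of the side chain (the 1,4-cis outcome known for 4-alkyl six-membered oxocarbenium ions, reinforced by delivery from the O–AlMe2 group), which should set C6 as (R) with CH3 axial and the homoprenyl chain equatorial; the closest known reaction types are the Lewis-acid substitution of cyclic peroxyketals by silyl nucleophiles via peroxycarbenium ions and the C-alkylation of lactol derivatives of peroxide-containing trioxanes with organoaluminium reagents.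

**Step 9**
Reactants: 15 the 6-methyl-1,2-dioxane alcohol
Product: 16 (2S)-2-[(3S,6R)-6-methyl-6-(4-methylpent-3-en-1-yl)-1,2-dioxan-3-yl]propanoic acid
Conditions: TEMPO (cat.), PhI(OAc)2, MeCN/pH 7 buffer, rt
Reagents that add atoms: water, O
Why: TEMPO/PhI(OAc)2 oxidation takes the primary alcohol through the aldehyde hydrate to the acid under near-neutral conditions that spare the dialkyl peroxide, the alkene and the α-stereocentre (descriptor R to S through CIP priorities only).

**Step 10**
Reactants: 16 the dioxane propanoic acid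
Product: 17 methyl (2S)-2-[(3S,6R)-6-methyl-6-(4-methylpent-3-en-1-yl)-1,2-dioxan-3-yl]propanoate
Conditions: TMSCHN2, MeOH/toluene, 0 °C
Reagents that add atoms: (trimethylsilyl)diazomethane, C[Si](C)(C)C=[N+]=[N-]
Why: O-Methylation of the acid with the diazoalkane is neutral and cannot trigger retro-oxa-Michael opening of the β-peroxy ester.

**Step 11**
Reactants: 17 the dioxane methyl ester
Product: 18 methyl (2S)-2-[(3S,6R)-6-[(3E)-5-hydroxy-4-methylpent-3-en-1-yl]-6-methyl-1,2-dioxan-3-yl]propanoate
Conditions: SeO2 (cat.), t-BuOOH, salicylic acid (cat.), CH2Cl2, rt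
Reagents that add atoms: tert-butyl hydroperoxide, CC(C)(C)OO; selenium dioxide, O=[Se]=O
Why: Riley allylic oxidation (ene reaction, then [2,3]-shift) of the gem-dimethyl alkene takes place at the (E)-methyl group and should give the (E)-allylic alcohol, in a medium that the dioxane tolerates.

**Step 12**
Reactants: 18 the (E)-allylic alcohol
Product: 20 methyl (2S)-2-[(3S,6R)-6-[(3E)-5-bromo-4-methylpent-3-en-1-yl]-6-methyl-1,2-dioxan-3-yl]propanoate, via allylic mesylate 19 (not isolated)
Conditions: MsCl, Et3N, CH2Cl2, −40 °C; LiBr, THF, 0 °C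
Reagents that add atoms: lithium bromide, [Li+].[Br-]
Why: Mesylation and SN2 displacement by bromide at the primary allylic carbon keep the (E)-geometry and avoid phosphines, which could reduce the peroxide.

**Step 13**
Reactants: 21 2-(2,6,6-trimethylcyclohex-1-en-1-yl)acetaldehyde
Product: 22 2-(2,6,6-trimethylcyclohex-1-en-1-yl)acetic acid
Conditions: NaClO2, NaH2PO4, 2-methylbut-2-ene, t-BuOH/H2O, rt
Reagents that add atoms: sodium chlorite, [Na+].[O-]Cl=O
Why: Pinnick oxidation converts the β,γ-unsaturated aldehyde into the acid without moving the tetrasubstituted double bond, the alkene scavenger removing HOCl.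

**Step 14**
Reactants: 22 2-(2,6,6-trimethylcyclohex-1-en-1-yl)acetic acid
Product: 23 prop-2-en-1-yl 2-(2,6,6-trimethylcyclohex-1-en-1-yl)acetate
Conditions: allyl bromide, K2CO3, DMF, rt
Reagents that add atoms: allyl bromide, C=CCBr
Why: SN2 O-alkylation of the potassium carboxylate installs the allyl ester that Pd(0) removes later.

**Step 15**
Reactants: 23 the allyl ester
Product: 24 prop-2-en-1-yl 2-(2,6,6-trimethyl-3-oxocyclohex-1-en-1-yl)acetate
Conditions: CrO3, 3,5-dimethylpyrazole, CH2Cl2, −20 °C
Reagents that add atoms: chromium trioxide, O=[Cr](=O)=O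
Why: Allylic oxidation with the Cr(VI)–pyrazole complex attacks the only ring CH2 next to the tetrasubstituted alkene (C3) and should give the enone; the exocyclic CH2 is deactivated by the ester and shielded by the gem-dimethyl group.

**Step 16**
Reactants: 24 prop-2-en-1-yl 2-(2,6,6-trimethyl-3-oxocyclohex-1-en-1-yl)acetate; 20 the (E)-allylic bromide
Product: 28 methyl (2S)-2-[(3S,6R)-6-methyl-6-[(3E)-4-methyl-6-(2,6,6-trimethyl-3-oxocyclohex-1-en-1-yl)hex-3-en-1-yl]-1,2-dioxan-3-yl]propanoate, via sodium dienolate 25 (not isolated), via alkylated allyl ester 26 (not isolated), via β-keto acid 27 (not isolated)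
Conditions: NaH (1.0 equiv), THF/DMF, 0 °C; 20, 0 °C → rt; then Pd(PPh3)4 (5 mol %), morpholine, rt → 60 °C
Reagents that add atoms: none
Why: NaH removes a proton from the exocyclic CH2 of 24, which is activated twice (α to the allyl ester, γ to the ring enone), and the delocalised sodium dienolate displaces bromide from the primary allylic carbon of 20 in an SN2 reaction that forms the CH2–CH2 bond and leaves the (E)-alkene untouched. The closest known reaction type is the acetoacetic ester alkylation in its vinylogous form, as in the C-alkylation of 3-substituted Hagemann's-ester enolates at the carbon next to the ester. No ring is closed, and the only new stereocentre (the ester-bearing CH of 26) forms as a mixture and is erased when Pd(0)/morpholine removes the allyl group (Tsuji-type deallylation) and the vinylogous β-keto acid 27 loses CO2 to the conjugated enone. The step needs carbon instead of oxygen alkylation and attack through the exocyclic carbon instead of ring C2: the soft allylic bromide favours carbon, ring C2 is fully substituted and crowded, and alkylation at the exocyclic carbon keeps the enone conjugated. The peroxide and the β-peroxy ester must survive: the stabilised dienolate is a weak base and is formed before 20 is added, so neither E1cB opening nor Kornblum–DeLaMare fragmentation of the dioxane should compete. SN2 over SN2′ is secured by the unhindered CH2Br terminus.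

**Compound list**
1 | 5-bromo-2-methylpent-2-ene | CC(C)=CCCBr | starting material
2 | methyl 4-chloro-4-oxobutanoate | COC(=O)CCC(Cl)=O | starting material
3 | (4-methylpent-3-en-1-yl)magnesium bromide | CC(C)=CCC[Mg]Br | intermediate (not isolated)
4 | methyl 8-methyl-4-oxonon-7-enoate | COC(=O)CCC(=O)CCC=C(C)C | intermediate
5 | methyl 4,4-dimethoxy-8-methylnon-7-enoate | COC(=O)CCC(OC)(OC)CCC=C(C)C | intermediate
6 | 4,4-dimethoxy-8-methylnon-7-enal | O=CCCC(OC)(OC)CCC=C(C)C | intermediate
7 | (4S)-4-benzyl-3-propanoyl-1,3-oxazolidin-2-one | CCC(=O)N1[C@@H](Cc2ccccc2)COC1=O | starting material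
8 | (Z)-dibutylboron enolate of 7 | C/C=C(\OB(CCCC)CCCC)N1[C@@H](Cc2ccccc2)COC1=O | intermediate (not isolated)
9 | (4S)-4-benzyl-3-[(2S,3R)-3-hydroxy-6,6-dimethoxy-2,10-dimethylundec-9-enoyl]-1,3-oxazolidin-2-one | O=C(N1[C@@H](Cc2ccccc2)COC1=O)[C@@H](C)[C@H](O)CCC(OC)(OC)CCC=C(C)C | intermediate
10 | (2R,3R)-6,6-dimethoxy-2,10-dimethylundec-9-ene-1,3-diol | OC[C@@H](C)[C@H](O)CCC(OC)(OC)CCC=C(C)C | intermediate
11 | (2R,3R)-3-hydroxy-6,6-dimethoxy-2,10-dimethylundec-9-en-1-yl 4-methylbenzenesulfonate | Cc1ccc(cc1)S(=O)(=O)OC[C@@H](C)[C@H](O)CCC(OC)(OC)CCC=C(C)C | intermediate (not isolated)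
12 | (2R,3R)-2-(3,3-dimethoxy-7-methyloct-6-en-1-yl)-3-methyloxetane | C[C@@H]1CO[C@@H]1CCC(OC)(OC)CCC=C(C)C | intermediate
13 | (2R,3R)-2-(3-hydroperoxy-3-methoxy-7-methyloct-6-en-1-yl)-3-methyloxetane | C[C@@H]1CO[C@@H]1CCC(OC)(OO)CCC=C(C)C | intermediate (not isolated)
14 | (2R)-2-[(3S)-6-methoxy-6-(4-methylpent-3-en-1-yl)-1,2-dioxan-3-yl]propan-1-ol, both C6 epimers | OC[C@@H](C)[C@@H]1CCC(OC)(CCC=C(C)C)OO1 | intermediate
15 | (2R)-2-[(3S,6R)-6-methyl-6-(4-methylpent-3-en-1-yl)-1,2-dioxan-3-yl]propan-1-ol | OC[C@@H](C)[C@@H]1CC[C@@](C)(CCC=C(C)C)OO1 | intermediate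
16 | (2S)-2-[(3S,6R)-6-methyl-6-(4-methylpent-3-en-1-yl)-1,2-dioxan-3-yl]propanoic acid | OC(=O)[C@@H](C)[C@@H]1CC[C@@](C)(CCC=C(C)C)OO1 | intermediate
17 | methyl (2S)-2-[(3S,6R)-6-methyl-6-(4-methylpent-3-en-1-yl)-1,2-dioxan-3-yl]propanoate | COC(=O)[C@@H](C)[C@@H]1CC[C@@](C)(CCC=C(C)C)OO1 | intermediate
18 | methyl (2S)-2-[(3S,6R)-6-[(3E)-5-hydroxy-4-methylpent-3-en-1-yl]-6-methyl-1,2-dioxan-3-yl]propanoate | COC(=O)[C@@H](C)[C@@H]1CC[C@@](C)(CC/C=C(\C)CO)OO1 | intermediate
19 | methanesulfonate of 18 | COC(=O)[C@@H](C)[C@@H]1CC[C@@](C)(CC/C=C(\C)COS(C)(=O)=O)OO1 | intermediate (not isolated)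
20 | methyl (2S)-2-[(3S,6R)-6-[(3E)-5-bromo-4-methylpent-3-en-1-yl]-6-methyl-1,2-dioxan-3-yl]propanoate | COC(=O)[C@@H](C)[C@@H]1CC[C@@](C)(CC/C=C(\C)CBr)OO1 | intermediate
21 | 2-(2,6,6-trimethylcyclohex-1-en-1-yl)acetaldehyde (β-homocyclocitral) | O=CCC1=C(C)CCCC1(C)C | starting material
22 | 2-(2,6,6-trimethylcyclohex-1-en-1-yl)acetic acid | OC(=O)CC1=C(C)CCCC1(C)C | intermediate
23 | prop-2-en-1-yl 2-(2,6,6-trimethylcyclohex-1-en-1-yl)acetate | C=CCOC(=O)CC1=C(C)CCCC1(C)C | intermediate
24 | prop-2-en-1-yl 2-(2,6,6-trimethyl-3-oxocyclohex-1-en-1-yl)acetate | C=CCOC(=O)CC1=C(C)C(=O)CCC1(C)C | intermediate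
25 | sodium dienolate of 24 | [Na+].[O-]C1=C(C)C(=CC(=O)OCC=C)C(C)(C)CC1 | intermediate (not isolated)
26 | allyl ester of the C-alkylated acid: the target with CO2CH2CH=CH2 on the CH2 next to the cyclohexenone (both epimers at that carbon) | COC(=O)[C@@H](C)[C@@H]1CC[C@@](C)(CC/C=C(\C)CC(C(=O)OCC=C)C2=C(C)C(=O)CCC2(C)C)OO1 | intermediate (not isolated)
27 | the corresponding carboxylic acid (vinylogous β-keto acid) | COC(=O)[C@@H](C)[C@@H]1CC[C@@](C)(CC/C=C(\C)CC(C(O)=O)C2=C(C)C(=O)CCC2(C)C)OO1 | intermediate (not isolated)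
28 | methyl (2S)-2-[(3S,6R)-6-methyl-6-[(3E)-4-methyl-6-(2,6,6-trimethyl-3-oxocyclohex-1-en-1-yl)hex-3-en-1-yl]-1,2-dioxan-3-yl]propanoate | COC(=O)[C@@H](C)[C@@H]1CC[C@@](C)(CC/C=C(\C)CCC2=C(C)C(=O)CCC2(C)C)OO1 | target

**Totals.** Total step count: 16. Longest linear sequence: 13 steps (steps 1–12, then step 16).

**Steps most likely to fail**

1. Step 8 (proposed new method). The organoaluminium reagent may attack the O–O bond, the peroxycarbenium ion may fragment by carbon-to-oxygen migration before methyl transfer, or methyl delivery may lack facial selectivity. The fallback uses known chemistry and sets out from 12. Hydrolysis of the ketal (PPTS, wet acetone) should give the oxetanyl ketone F1, and Wittig methylenation (Ph3P=CH2) the 1,1-disubstituted alkene F2. Mukaiyama–Isayama hydroperoxysilylation (Co(thd)2, Et3SiH, O2), which should take the 1,1-disubstituted alkene before the trisubstituted one, gives the tertiary triethylsilyl peroxide F3 as both epimers. Methanolysis (PPTS, MeOH) frees the tertiary hydroperoxide F4, which opens the oxetane (Yb(OTf)3) to 15 and its C6 epimer F5. This path has no control at C6, so F5 is removed by chromatography. The route is rejoined at 15.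

2. Step 7. Methanol or hydrogen peroxide may open the activated oxetane intermolecularly, or the hydroperoxy ketal may fragment under the Lewis acid before the 6-exo closure. The fallback sets out from 10. Silylation of the primary alcohol (TBSCl, imidazole) gives the silyl ether F6, and mesylation of the secondary alcohol the mesylate F7. Ketal exchange (H2O2·urea, PPTS, MeOH) gives the hydroperoxy ketal F8. Intramolecular 6-exo-tet displacement of the mesylate (KOt-Bu, 18-crown-6) with inversion should give the silyl-protected dioxane F9, and TBAF returns to the route at 14.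

3. Step 16. The ambident dienolate may be alkylated at oxygen or at ring C2, or the base may open the β-peroxy ester. The fallback is a base-free Pd-catalysed Tsuji–Trost allylation and sets out from 18 and 22. Compound 18 is converted (ClCO2Me, pyridine) into the allylic methyl carbonate F10. Acid 22 is converted (Boc2O, DMAP, t-BuOH) into the tert-butyl ester F11, which is oxidised (CrO3, 3,5-dimethylpyrazole) to the tert-butyl keto ester F12. Pd2(dba)3/dppe should join F10 and F12 at the less hindered terminus of each partner to give the alkylated tert-butyl ester F13. Cleavage of the tert-butyl ester (TMSOTf, 2,6-lutidine; then water) returns to the route at 27, which is decarboxylated by warming to 28.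

**Further compounds**
F1 | step 8 | 7-methyl-1-[(2R,3R)-3-methyloxetan-2-yl]oct-6-en-3-one | C[C@@H]1CO[C@@H]1CCC(=O)CCC=C(C)C
F2 | step 8 | (2R,3R)-3-methyl-2-(7-methyl-3-methylideneoct-6-en-1-yl)oxetane | C[C@@H]1CO[C@@H]1CCC(=C)CCC=C(C)C
F3 | step 8 | {[3,7-dimethyl-1-((2R,3R)-3-methyloxetan-2-yl)oct-6-en-3-yl]peroxy}triethylsilane, both epimers | C[C@@H]1CO[C@@H]1CCC(C)(OO[Si](CC)(CC)CC)CCC=C(C)C
F4 | step 8 | (2R,3R)-2-(3-hydroperoxy-3,7-dimethyloct-6-en-1-yl)-3-methyloxetane, both epimers | C[C@@H]1CO[C@@H]1CCC(C)(OO)CCC=C(C)C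
F5 | step 8 | (2R)-2-[(3S,6S)-6-methyl-6-(4-methylpent-3-en-1-yl)-1,2-dioxan-3-yl]propan-1-ol | OC[C@@H](C)[C@@H]1CC[C@](C)(CCC=C(C)C)OO1
F6 | step 7 | (2R,3R)-1-[(tert-butyldimethylsilyl)oxy]-6,6-dimethoxy-2,10-dimethylundec-9-en-3-ol | CC(C)(C)[Si](C)(C)OC[C@@H](C)[C@H](O)CCC(OC)(OC)CCC=C(C)C
F7 | step 7 | (2R,3R)-1-[(tert-butyldimethylsilyl)oxy]-6,6-dimethoxy-2,10-dimethylundec-9-en-3-yl methanesulfonate | CC(C)(C)[Si](C)(C)OC[C@@H](C)[C@H](OS(C)(=O)=O)CCC(OC)(OC)CCC=C(C)C
F8 | step 7 | (2R,3R)-1-[(tert-butyldimethylsilyl)oxy]-6-hydroperoxy-6-methoxy-2,10-dimethylundec-9-en-3-yl methanesulfonate | CC(C)(C)[Si](C)(C)OC[C@@H](C)[C@H](OS(C)(=O)=O)CCC(OC)(OO)CCC=C(C)C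
F9 | step 7 | tert-butyl{(2R)-2-[(3S)-6-methoxy-6-(4-methylpent-3-en-1-yl)-1,2-dioxan-3-yl]propoxy}dimethylsilane | CC(C)(C)[Si](C)(C)OC[C@@H](C)[C@@H]1CCC(OC)(CCC=C(C)C)OO1
F10 | step 16 | methyl (2S)-2-[(3S,6R)-6-{(3E)-5-[(methoxycarbonyl)oxy]-4-methylpent-3-en-1-yl}-6-methyl-1,2-dioxan-3-yl]propanoate | COC(=O)[C@@H](C)[C@@H]1CC[C@@](C)(CC/C=C(\C)COC(=O)OC)OO1
F11 | step 16 | tert-butyl 2-(2,6,6-trimethylcyclohex-1-en-1-yl)acetate | CC(C)(C)OC(=O)CC1=C(C)CCCC1(C)C
F12 | step 16 | tert-butyl 2-(2,6,6-trimethyl-3-oxocyclohex-1-en-1-yl)acetate | CC(C)(C)OC(=O)CC1=C(C)C(=O)CCC1(C)C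
F13 | step 16 | tert-butyl ester analogue of 26 | COC(=O)[C@@H](C)[C@@H]1CC[C@@](C)(CC/C=C(\C)CC(C(=O)OC(C)(C)C)C2=C(C)C(=O)CCC2(C)C)OO1
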